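**Retrosynthetic overview**
1. Numbering: C1 = CO2H, C3/C5 = dioxolane carbons, C7/C11 = CHMe, C15 = benzylic CH2. C2–C3 is cut first (acetate unit added to a C3 peroxycarbenium ion). C5–OO is cut next (H2O2 opens a C5 oxetane with inversion). Both cuts lead back to methyl ketone 10.
2. Key disconnection C12–C13: radical ring opening of trimethylcyclooctanol 5 with Giese capture by phenyl vinyl ketone 6. One operation should give the C5 methyl ketone, the C12–C13 bond and the phenyl terminus, which is 20 of the 25 carbons.
3. Enabling feature: the acyclic stretch C6–C12, CH2–CHMe–(CH2)3–CHMe–CH2, is a hidden C2-symmetric (R,R)-2,6-dimethylheptane-1,7-diyl unit (7R and 11S differ only through CIP ranking). Tying C6 and C12 to C5 gives a strained cyclooctane, and cleavage of either breakable ring bond (C5–C6 or C5–C12) gives the same product.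
4. Stereocentres: C11 and C7 come from two Cu-catalysed asymmetric conjugate additions to cycloocta-2,7-dienone. C5 comes from a catalytic asymmetric Corey–Chaykovsky epoxidation followed by inversion. C3 comes from a catalyst-controlled addition.
5. Ring order: cyclooctane (bought, temporary, opened in step 5), oxirane (step 7), oxetane (step 9), 1,2-dioxolane (step 11). The phenyl ring is bought.

Key step: step 5

Assumption: the absolute sense of induction of the three chiral catalysts (Cu–phosphoramidite in steps 2 and 3, LLB in step 7, IDPi in step 13) is taken as written; if one of them delivers the opposite face, its enantiomer is used.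

Step 1
Reactants: 1 cyclooctanone
Product: 2 (2Z,7Z)-cycloocta-2,7-dien-1-one
Conditions: IBX (4 equiv), DMSO/PhF, 85 °C
Reagents that add atoms: none
Why: IBX-mediated α,β-dehydrogenation of a ketone, run on both equivalent α-methylene groups, should give the cross-conjugated dienone, and the eight-membered ring holds both alkenes Z.

Step 2
Reactants: 2 (2Z,7Z)-cycloocta-2,7-dien-1-one
Product: 3 (2Z,7R)-7-methylcyclooct-2-en-1-one
Conditions: Me2Zn, Cu(OTf)2 (2.5 mol %), (R,S,S)-binaphthyl bis(1-phenylethyl)phosphoramidite (5 mol %), toluene, −25 °C; then 1 M HCl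
Reagents that add atoms: dimethylzinc C[Zn]C
Why: In this copper-catalysed asymmetric conjugate addition of a dialkylzinc, the chiral Cu–phosphoramidite complex selects one face of either of the two homotopic enone units, which sets the future C11 (R in 3), and a second addition cannot occur before the acidic work-up.

Step 3
Reactants: 3 (2Z,7R)-7-methylcyclooct-2-en-1-one
Product: 4 (3R,7R)-3,7-dimethylcyclooctan-1-one
Conditions: Me2Zn, Cu(OTf)2 (2.5 mol %), same phosphoramidite (5 mol %), toluene, −25 °C; then 1 M HCl
Reagents that add atoms: dimethylzinc C[Zn]C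
Why: A second copper-catalysed asymmetric conjugate addition with the same ligand should impose the same local sense at the future C7, giving the trans, C2-symmetric ketone, while the minor enantiomer of 3 is channelled mainly into the separable meso cis isomer.

Step 4
Reactants: 4 (3R,7R)-3,7-dimethylcyclooctan-1-one
Product: 5 (3R,7R)-1,3,7-trimethylcyclooctan-1-ol
Conditions: MeMgBr, LaCl3·2LiCl, THF, 0 °C; then aq. NH4Cl
Reagents that add atoms: methylmagnesium bromide C[Mg]Br
Why: In this lanthanide-tempered Grignard 1,2-addition (enolisation suppressed), the two carbonyl faces of C2-symmetric 4 are homotopic and the carbinol carbon carries two identical ring arms, so a single alcohol without a new stereocentre should result.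

Step 5
Reactants: 5 (3R,7R)-1,3,7-trimethylcyclooctan-1-ol; 6 phenyl vinyl ketone (1-phenylprop-2-en-1-one)
Product: 9 (5R,9R)-5,9-dimethyl-1-phenyldodecane-1,11-dione, via alkoxyl radical 7 (not isolated), via ring-opened primary radical 8 (not isolated)
Conditions: CeCl3 (5 mol %), nBu4NCl (10 mol %), 9,10-diphenylanthracene (5 mol %), 6 (2 equiv, slow addition), MeCN, 400 nm LED, rt
Reagents that add atoms: none
Why: The cerium(IV) alkoxide of 5 undergoes ligand-to-metal charge transfer under 400 nm light to give alkoxyl radical 7, β-scission of a ring C–C bond releases the medium-ring (transannular) strain and gives methyl ketone radical 8, and this nucleophilic primary radical adds to the unsubstituted terminus of the electron-poor enone 6 (Giese addition) to make the C12–C13 bond; the α-keto radical is then reduced by the photoexcited diphenylanthracene relay, which also returns Ce(III) to Ce(IV), and is protonated, so the step is redox-neutral and loses no atom. The closest known reaction type is the cerium-photocatalysed deconstructive C–C cleavage of unstrained secondary and tertiary cycloalkanols with capture of the distal radical by electron-deficient alkenes. No ring is closed (the temporary cyclooctane is opened) and no stereocentre is created, and C7 and C11 lie β to the reacting atoms and are carried through unchanged. Site selectivity between the two ring bonds at the carbinol carbon is not needed, because both arms are constitutionally and configurationally identical and either cleavage gives the same 8. Ring scission must win over loss of a methyl radical and over transannular 1,5-hydrogen abstraction, which is secured by the tertiary carbinol, by the strain released and by the primary radical being more stable than methyl. Slow addition of 6 in moderate excess should keep polymerisation down while still outrunning 1,5-hydrogen shifts in 8.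

Step 6
Reactants: 9 (5R,9R)-5,9-dimethyl-1-phenyldodecane-1,11-dione
Product: 10 (4R,8S)-4,8-dimethyl-12-phenyldodecan-2-one
Conditions: H2 (3 atm), 10 % Pd/C, AcOH, cat. HClO4, rt
Reagents that add atoms: none
Why: Catalytic hydrogenolysis takes the benzylic C=O to CH2, the dialkyl ketone is not reduced over Pd/C, and neither stereocentre is α to a carbonyl, so nothing can epimerise.

Step 7
Reactants: 10 (4R,8S)-4,8-dimethyl-12-phenyldodecan-2-one
Product: 11 (2S)-2-[(2R,6S)-2,6-dimethyl-10-phenyldecyl]-2-methyloxirane
Conditions: Me3S(O)I, NaH, THF (ylide, 1.2 equiv); (S)-La-Li3-tris(binaphthoxide) (LLB, 5 mol %), (2,4,6-(MeO)3C6H2)3P=O (5 mol %), 5 Å MS, THF, rt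
Reagents that add atoms: trimethylsulfoxonium iodide (as its methylide) C[S+](C)(C)=O.[I-]
Why: In this catalytic asymmetric Corey–Chaykovsky epoxidation of a methyl ketone, the La/Li binaphthoxide–phosphine oxide complex binds ketone and ylide, tells CH3 from the CH2R arm and delivers CH2 to one face, so C5 is set as S in 11 under reagent control, and one equivalent of ylide at room temperature stops at the oxirane.

Step 8
Reactants: 11 (2S)-2-[(2R,6S)-2,6-dimethyl-10-phenyldecyl]-2-methyloxirane
Product: 12 (4R,6R,10S)-4,6,10-trimethyl-14-phenyltetradec-1-en-4-ol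
Conditions: CH2=CHMgBr, CuI (10 mol %), THF, −30 to 0 °C; then aq. NH4Cl
Reagents that add atoms: vinylmagnesium bromide C=C[Mg]Br
Why: The vinyl Grignard reagent opens the 2,2-disubstituted oxirane by copper-catalysed SN2 attack at its unhindered CH2, the C5–O bond is untouched, and the configuration is retained (the descriptor changes only through CIP ranking).

Step 9
Reactants: 12 (4R,6R,10S)-4,6,10-trimethyl-14-phenyltetradec-1-en-4-ol
Product: 13 (2S)-2-[(2R,6S)-2,6-dimethyl-10-phenyldecyl]-2,4-dimethyloxetane (C4 epimers)
Conditions: Co(salen) catalyst (5 mol %), N-fluoro-2,4,6-trimethylpyridinium triflate, (Me2SiH)2O, PhCF3, rt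
Reagents that add atoms: none
Why: In this cobalt-hydride hydrogen-atom-transfer/radical–polar crossover cycloisomerisation of a homoallylic alcohol, hydrogen goes to the terminal CH2, the oxidised secondary alkylcobalt centre at C3 is displaced 4-exo-tet by the tertiary hydroxyl with the C5–O bond retained, and the C3 epimer mixture is harmless because C3 becomes sp2 in step 11.

Step 10
Reactants: 13 (2S)-2-[(2R,6S)-2,6-dimethyl-10-phenyldecyl]-2,4-dimethyloxetane (C4 epimers)
Product: 14 (4R,6R,10S)-4-hydroperoxy-4,6,10-trimethyl-14-phenyltetradecan-2-ol (C2 epimers)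
Conditions: anhydrous ethereal H2O2 (excess), TMSOTf (0.2 equiv), Et2O, −78 to −20 °C
Reagents that add atoms: hydrogen peroxide OO
Why: In this Lewis acid-mediated perhydrolysis of a tertiary oxetane, strain release and the better-stabilised partial cation direct H2O2 to C5, and attack from the rear of the still-bound oxetane oxygen (tight, SN2-like at low temperature) should invert C5 to the R configuration of the target.

Step 11
Reactants: 14 (4R,6R,10S)-4-hydroperoxy-4,6,10-trimethyl-14-phenyltetradecan-2-ol (C2 epimers)
Product: 16 (5R)-5-[(2R,6S)-2,6-dimethyl-10-phenyldecyl]-3,5-dimethyl-1,2-dioxolan-3-ol (C3 anomers), via hydroperoxy ketone 15 (not isolated)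
Conditions: Dess–Martin periodinane, CH2Cl2, 0 °C
Reagents that add atoms: none
Why: Dess–Martin oxidation of the secondary alcohol should tolerate the tertiary hydroperoxide (no α-hydrogen), and 15 should close spontaneously by 5-exo-trig addition of OOH to the ketone, forming the dioxolane ring with C5 untouched.

Step 12
Reactants: 16 (5R)-5-[(2R,6S)-2,6-dimethyl-10-phenyldecyl]-3,5-dimethyl-1,2-dioxolan-3-ol (C3 anomers)
Product: 17 (5R)-5-[(2R,6S)-2,6-dimethyl-10-phenyldecyl]-3,5-dimethyl-1,2-dioxolan-3-yl acetate (C3 anomers)
Conditions: Ac2O, pyridine, DMAP (cat.), CH2Cl2, 0 °C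
Reagents that add atoms: acetic anhydride CC(=O)OC(C)=O
Why: O-acylation of the peroxyhemiketal hydroxyl, as practised on 1,2-dioxolan-3-ols, installs an ionisable leaving group at C3, and low temperature should suppress retro-addition of the ring-opened form.

Step 13
Reactants: 17 (5R)-5-[(2R,6S)-2,6-dimethyl-10-phenyldecyl]-3,5-dimethyl-1,2-dioxolan-3-yl acetate (C3 anomers)
Product: 19 methyl 2-[(3R,5R)-5-[(2R,6S)-2,6-dimethyl-10-phenyldecyl]-3,5-dimethyl-1,2-dioxolan-3-yl]acetate, via peroxycarbenium ion 18 (not isolated)
Conditions: confined chiral imidodiphosphorimidate acid ((S,S)-IDPi, 5 mol %), CH2=C(OMe)OTBS (2 equiv), toluene, −78 °C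
Reagents that add atoms: 1-methoxy-1-(tert-butyldimethylsilyloxy)ethene C=C(OC)O[Si](C)(C)C(C)(C)C
Why: Proposed new method: the silylated IDPi (a silylium Lewis acid) should abstract acetate from both anomers of 17 to give the planar peroxycarbenium ion 18 paired with the confined chiral anion, which shields one face of C3 so that the silyl ketene acetal attacks syn to the C5 decyl arm and sets C3 as R (catalyst control, since C5 only distinguishes CH3 from CH2R and exerts almost no bias), with silyl transfer to acetate turning the catalyst over; the closest known reaction types are the TiCl4- or SnCl4-mediated substitution of 3-alkoxy- and 3-acetoxy-1,2-dioxolanes by silyl ketene acetals through peroxycarbenium ions, and the counteranion-directed IDPi-catalysed Mukaiyama-type additions of silyl ketene acetals to cyclic aliphatic oxocarbenium ions and to methyl alkyl ketones.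

Step 14
Reactants: 19 methyl 2-[(3R,5R)-5-[(2R,6S)-2,6-dimethyl-10-phenyldecyl]-3,5-dimethyl-1,2-dioxolan-3-yl]acetate
Product: 20 2-[(3R,5R)-5-[(2R,6S)-2,6-dimethyl-10-phenyldecyl]-3,5-dimethyl-1,2-dioxolan-3-yl]acetic acid
Conditions: LiOH, THF/H2O, 0 °C; then 1 M HCl
Reagents that add atoms: lithium hydroxide [Li+].[OH-]
Why: In this ester saponification, both peroxide carbons are fully substituted so Kornblum–DeLaMare cleavage is impossible, low temperature should avoid retro-oxa-Michael opening, and no stereocentre is touched.

**Compound list**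
1 | cyclooctanone | O=C1CCCCCCC1 | starting material
2 | (2Z,7Z)-cycloocta-2,7-dien-1-one | O=C1/C=C\CCC/C=C\1 | intermediate
3 | (2Z,7R)-7-methylcyclooct-2-en-1-one | C[C@@H]1CCC/C=C\C(=O)C1 | intermediate
4 | (3R,7R)-3,7-dimethylcyclooctan-1-one | C[C@@H]1CCC[C@@H](C)CC(=O)C1 | intermediate
5 | (3R,7R)-1,3,7-trimethylcyclooctan-1-ol | C[C@@H]1CCC[C@@H](C)CC(C)(O)C1 | intermediate
6 | phenyl vinyl ketone (1-phenylprop-2-en-1-one) | C=CC(=O)c1ccccc1 | starting material
7 | 1,3,7-trimethylcyclooctan-1-yloxyl radical (configuration as in 5) | C[C@@H]1CCC[C@@H](C)CC(C)([O])C1 | intermediate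
8 | ring-opened 2,6-dimethyl-8-oxononyl radical (configuration as in 5) | C[C@@H]([CH2])CCC[C@@H](C)CC(C)=O | intermediate
9 | (5R,9R)-5,9-dimethyl-1-phenyldodecane-1,11-dione | C[C@@H](CCCC(=O)c1ccccc1)CCC[C@@H](C)CC(C)=O | intermediate
10 | (4R,8S)-4,8-dimethyl-12-phenyldodecan-2-one | C[C@@H](CCCCc1ccccc1)CCC[C@@H](C)CC(C)=O | intermediate
11 | (2S)-2-[(2R,6S)-2,6-dimethyl-10-phenyldecyl]-2-methyloxirane | C[C@@H](CCCCc1ccccc1)CCC[C@@H](C)C[C@@]1(C)CO1 | intermediate
12 | (4R,6R,10S)-4,6,10-trimethyl-14-phenyltetradec-1-en-4-ol | C[C@@H](CCCCc1ccccc1)CCC[C@@H](C)C[C@@](O)(C)CC=C | intermediate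
13 | (2S)-2-[(2R,6S)-2,6-dimethyl-10-phenyldecyl]-2,4-dimethyloxetane (C4 epimers) | C[C@@H](CCCCc1ccccc1)CCC[C@@H](C)C[C@@]1(C)CC(C)O1 | intermediate
14 | (4R,6R,10S)-4-hydroperoxy-4,6,10-trimethyl-14-phenyltetradecan-2-ol (C2 epimers) | C[C@@H](CCCCc1ccccc1)CCC[C@@H](C)C[C@](OO)(C)CC(C)O | intermediate
15 | (4R,6R,10S)-4-hydroperoxy-4,6,10-trimethyl-14-phenyltetradecan-2-one | C[C@@H](CCCCc1ccccc1)CCC[C@@H](C)C[C@](OO)(C)CC(C)=O | intermediate
16 | (5R)-5-[(2R,6S)-2,6-dimethyl-10-phenyldecyl]-3,5-dimethyl-1,2-dioxolan-3-ol (C3 anomers) | C[C@@H](CCCCc1ccccc1)CCC[C@@H](C)C[C@]1(C)CC(C)(O)OO1 | intermediate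
17 | (5R)-5-[(2R,6S)-2,6-dimethyl-10-phenyldecyl]-3,5-dimethyl-1,2-dioxolan-3-yl acetate (C3 anomers) | C[C@@H](CCCCc1ccccc1)CCC[C@@H](C)C[C@]1(C)CC(C)(OC(C)=O)OO1 | intermediate
18 | (5R)-5-[(2R,6S)-2,6-dimethyl-10-phenyldecyl]-3,5-dimethyl-1,2-dioxolan-3-ylium (peroxycarbenium ion) | C[C@@H](CCCCc1ccccc1)CCC[C@@H](C)C[C@]1(C)CC(C)=[O+]O1 | intermediate
19 | methyl 2-[(3R,5R)-5-[(2R,6S)-2,6-dimethyl-10-phenyldecyl]-3,5-dimethyl-1,2-dioxolan-3-yl]acetate | C[C@@H](CCCCc1ccccc1)CCC[C@@H](C)C[C@]1(C)C[C@](C)(CC(=O)OC)OO1 | intermediate
20 | 2-[(3R,5R)-5-[(2R,6S)-2,6-dimethyl-10-phenyldecyl]-3,5-dimethyl-1,2-dioxolan-3-yl]acetic acid | C[C@@H](CCCCc1ccccc1)CCC[C@@H](C)C[C@]1(C)C[C@](C)(CC(=O)O)OO1 | target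

Total step count: 14. Longest linear sequence: 14 steps, from cyclooctanone 1.

**Steps most likely to fail**

Step 13.
- What may go wrong: the ion pair may discriminate poorly between the faces of a fully substituted peroxycarbenium ion, or the strong silylium acid may trigger heterolysis of the O–O bond.
- Fallback: catalyst control is given up in favour of the known stoichiometric substitution followed by separation.
- It sets out from 17. TiCl4 and 1-(tert-butylthio)-1-(trimethylsilyloxy)ethene in CH2Cl2 at −78 °C should give both C3 epimers of the thioester.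
- The cis isomer, S-tert-butyl 2-[(3R,5R)-5-[(2R,6S)-2,6-dimethyl-10-phenyldecyl]-3,5-dimethyl-1,2-dioxolan-3-yl]ethanethioate F1, is separated by chromatography.
- Hydrolysis with LiOH/H2O2 brings the route back at 20.

Step 5.
- What may go wrong: transannular 1,5-hydrogen abstraction by the alkoxyl radical may compete with β-scission, the hindered tertiary alcohol may bind poorly to cerium, or the enone acceptor may polymerise.
- Fallback: the radical opening is replaced by a polar ring cleavage and an olefination. It sets out from 4.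
- LDA/TMSCl should give the single enol ether [(3R,7R)-3,7-dimethylcyclooct-1-en-1-yl]oxy-trimethylsilane F2; the C2 symmetry makes both α-sites equivalent.
- Ozonolysis with Me2S work-up should give (3R,7R)-3,7-dimethyl-8-oxooctanoic acid F3.
- Wittig olefination with the ylide from (3-phenylpropyl)triphenylphosphonium bromide makes C12–C13 as an alkene in (3R,7R,8Z)-3,7-dimethyl-11-phenylundec-8-enoic acid F4.
- H2 over Pd/C should give (3R,7S)-3,7-dimethyl-11-phenylundecanoic acid F5.
- Two equivalents of MeLi bring the route back at 10.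

Step 9.
- What may go wrong: the alkene may isomerise or be simply reduced, or the hindered tertiary hydroxyl may fail to displace the alkylcobalt centre in the strained 4-exo mode.
- Fallback: the cycloisomerisation is replaced by hydration and a Williamson closure. It sets out from 12.
- Oxymercuration–demercuration (Hg(OAc)2, THF/H2O; NaBH4) should give (4S,6R,10S)-4,6,10-trimethyl-14-phenyltetradecane-2,4-diol F6 as C2 epimers.
- MsCl/Et3N should sulfonylate only the secondary hydroxyl, giving (4S,6R,10S)-4-hydroxy-4,6,10-trimethyl-14-phenyltetradecan-2-yl methanesulfonate F7.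
- KOtBu closes the ring and brings the route back at 13.

**Further compounds**
F1 | step 13 | S-tert-butyl 2-[(3R,5R)-5-[(2R,6S)-2,6-dimethyl-10-phenyldecyl]-3,5-dimethyl-1,2-dioxolan-3-yl]ethanethioate | C[C@@H](CCCCc1ccccc1)CCC[C@@H](C)C[C@]1(C)C[C@](C)(CC(=O)SC(C)(C)C)OO1
F2 | step 5 | [(3R,7R)-3,7-dimethylcyclooct-1-en-1-yl]oxy-trimethylsilane | C[C@@H]1CCC[C@@H](C)CC(O[Si](C)(C)C)=C1
F3 | step 5 | (3R,7R)-3,7-dimethyl-8-oxooctanoic acid | C[C@@H](C=O)CCC[C@@H](C)CC(=O)O
F4 | step 5 | (3R,7R,8Z)-3,7-dimethyl-11-phenylundec-8-enoic acid | C[C@@H](/C=C\CCc1ccccc1)CCC[C@@H](C)CC(=O)O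
F5 | step 5 | (3R,7S)-3,7-dimethyl-11-phenylundecanoic acid | C[C@@H](CCCCc1ccccc1)CCC[C@@H](C)CC(=O)O
F6 | step 9 | (4S,6R,10S)-4,6,10-trimethyl-14-phenyltetradecane-2,4-diol (C2 epimers) | C[C@@H](CCCCc1ccccc1)CCC[C@@H](C)C[C@@](O)(C)CC(C)O
F7 | step 9 | (4S,6R,10S)-4-hydroxy-4,6,10-trimethyl-14-phenyltetradecan-2-yl methanesulfonate (C2 epimers) | C[C@@H](CCCCc1ccccc1)CCC[C@@H](C)C[C@@](O)(C)CC(C)OS(C)(=O)=O
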